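**Retrosynthetic overview**
1. Last C–C bond: flavanone C2–aryl, by Pd(OCOCF3)2/(R)-t-BuPyOx conjugate addition of chroman-6-ylboronic acid 19 to 7-(benzyloxy)chromone 21 (sets 2S); the chromanone rings are bought as the chromone.
2. trans-Diol (3R,4S): Jacobsen–Katsuki epoxidation of 2H-chromene 11, then water opening at benzylic C4 with inversion; the C8 hydroxyl comes from the C8 silyl group (ICl, then Cu-catalysed O-benzylation).
3. Pyran ring of the chroman: aryne–enal annulation of aryl triflate 6 with 3-methylbut-2-enal, forming O1–C8a and C4a–C4 (and then O1–C2) in one operation.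
4. Enabling feature: in the benzene ring of the chroman, C8a (carrying O1) is para to C6 and flanked by C8 (OH) and C4a (bonded to C4). A symmetric 4-bromo-2,6-bis(trimethylsilyl)phenyl triflate therefore gives a single aryne, and its remaining C8 silyl group steers the aldehyde oxygen to C8a and later becomes the C8 hydroxyl.
5. Ring order: benzene ring of the chroman (from 2,4,6-tribromophenol) → pyran ring (step 3) → union with the preformed chromone (step 11).

Key step: step 3

Assumption: the PyOx/Pd addition to chromones is taken to follow the facial sense known for cyclic enones, so the (R)-ligand should give the 2S flavanone; if a model reaction shows the opposite, the (S)-ligand is used in step 11.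

**Route**

Step 1
Reactants: 1 2,4,6-tribromophenol
Product: 3 2,4-dibromo-6-(trimethylsilyl)phenol, via (2,4,6-tribromophenoxy)trimethylsilane 2 (not isolated)
Conditions: HMDS, THF, 70 °C; evaporate; n-BuLi (1.05 equiv), THF, −78 °C to rt; aq NH4Cl
Reagents that add atoms: hexamethyldisilazane, C[Si](C)(C)N[Si](C)(C)C
Why: O-silylation, then bromine–lithium exchange ortho to the silyloxy group and irreversible anionic 1,3 O→C silyl shift (retro-Brook rearrangement), which drains only an ortho aryllithium and so should leave the para bromine in place.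

Step 2
Reactants: 3 2,4-dibromo-6-(trimethylsilyl)phenol
Product: 6 4-bromo-2,6-bis(trimethylsilyl)phenyl trifluoromethanesulfonate, via silyl ether 4 (not isolated), via lithium 4-bromo-2,6-bis(trimethylsilyl)phenoxide 5 (not isolated)
Conditions: HMDS, THF, 70 °C; evaporate; n-BuLi (1.0 equiv), THF, −78 °C to 0 °C; Tf2O, −78 °C to rt
Reagents that add atoms: hexamethyldisilazane, C[Si](C)(C)N[Si](C)(C)C; trifluoromethanesulfonic anhydride, O=S(=O)(OS(=O)(=O)C(F)(F)F)C(F)(F)F
Why: a second retro-Brook rearrangement at the remaining ortho bromine and O-triflation of the lithium phenoxide in the same flask, the usual one-flask entry to ortho-silylaryl triflates.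

Step 3
Reactants: 6 4-bromo-2,6-bis(trimethylsilyl)phenyl trifluoromethanesulfonate; 7 3-methylbut-2-enal
Product: 11 6-bromo-2,2-dimethyl-8-(trimethylsilyl)-2H-chromene, via 5-bromo-3-(trimethylsilyl)benzyne 8 (not isolated), via benzoxete 9 (not isolated), via ortho-quinone methide 10 (not isolated)
Conditions: CsF (3 equiv), 7 (3 equiv), MeCN, 0 °C to rt
Reagents that add atoms: none
Why: Fluoride attacks either of the two equivalent trimethylsilyl groups of 6 and triflate leaves, so the symmetric precursor can give only aryne 8 (triple bond C4a–C8a, silicon on C8, bromine on C6). The carbonyl oxygen of 7 adds to the aryne and the aryl anion collapses on the oxocarbenium carbon (stepwise formal [2+2], forming O1–C8a and C4a–C4) to benzoxete 9, which opens by 4π electrocyclic ring opening to ortho-quinone methide 10; the pyran ring then closes by thermal disrotatory oxa-6π electrocyclization (O1–C2 bond), the closest known reaction type being the fluoride-mediated annulation of ortho-silylaryl triflate arynes with α,β-unsaturated aldehydes to 2H-chromenes. The step needs regioselectivity: in 3-silylarynes the electropositive silicon makes the adjacent aryne carbon the more linear and electrophilic one, so small nucleophiles add ortho to silicon, here the aldehyde oxygen at C8a, while the bulkier carbon terminus ends on C4a away from the silyl group, and the bromine para to C8a (aryl anion at C4a, meta to Br) works in the same direction. No stereocenter is formed (C2 carries two methyl groups and C3=C4 remains an alkene); C3 and C4 are set in steps 4 and 5. Excess 7 should suppress capture of 10 by a second aryne, and the aryl bromide and the remaining aryl–silicon bond should be inert to CsF at room temperature.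

Step 4
Reactants: 11 6-bromo-2,2-dimethyl-8-(trimethylsilyl)-2H-chromene
Product: 12 (3R,4R)-6-bromo-3,4-epoxy-2,2-dimethyl-8-(trimethylsilyl)chromane
Conditions: (R,R)-(salen)MnCl (5 mol %; salen = N,N'-bis(3,5-di-tert-butylsalicylidene)cyclohexane-1,2-diamine dianion, trivalent manganese), 4-phenylpyridine N-oxide (20 mol %), aq NaOCl (pH 11.3), CH2Cl2, 0 °C
Reagents that add atoms: sodium hypochlorite, [Na+].[O-]Cl
Why: Jacobsen–Katsuki epoxidation, for which 2,2-dimethyl-2H-chromenes are the best substrate class; the (R,R) catalyst should deliver oxygen to the face that gives the (3R,4R) epoxide (catalyst control of both centers).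

Step 5
Reactants: 12 (3R,4R)-6-bromo-3,4-epoxy-2,2-dimethyl-8-(trimethylsilyl)chromane
Product: 13 (3R,4S)-6-bromo-2,2-dimethyl-8-(trimethylsilyl)chromane-3,4-diol
Conditions: HClO4 (0.1 M), THF/H2O 3:1, 0 °C to rt
Reagents that add atoms: water, O
Why: acid-catalysed epoxide hydrolysis in which water attacks the benzylic C4 anti to the C3–O bond (inversion at C4, retention at C3), which should give the trans (3R,4S) diol; the electron-poor arene at this stage disfavours a free benzylic cation.

Step 6
Reactants: 13 (3R,4S)-6-bromo-2,2-dimethyl-8-(trimethylsilyl)chromane-3,4-diol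
Product: 14 (3R,4S)-6-bromo-3,4-bis(tert-butyldimethylsilyloxy)-2,2-dimethyl-8-(trimethylsilyl)chromane
Conditions: TBSOTf (3 equiv), 2,6-lutidine (4 equiv), CH2Cl2, 0 °C to rt
Reagents that add atoms: tert-butyldimethylsilyl trifluoromethanesulfonate, CC(C)(C)[Si](C)(C)OS(=O)(=O)C(F)(F)F
Why: silyl triflate silylation under buffered, non-ionising conditions protects both hindered secondary hydroxyls without touching the C4 configuration.

Step 7
Reactants: 14 (3R,4S)-6-bromo-3,4-bis(tert-butyldimethylsilyloxy)-2,2-dimethyl-8-(trimethylsilyl)chromane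
Product: 15 (3R,4S)-6-bromo-3,4-bis(tert-butyldimethylsilyloxy)-8-iodo-2,2-dimethylchromane
Conditions: ICl (1.1 equiv), CH2Cl2, −78 °C to 0 °C
Reagents that add atoms: iodine monochloride, ClI
Why: electrophilic ipso-iododesilylation, favoured at C8 by the β-silicon effect and by O1 ortho to it, while C5–H and C7–H are meta to O1 and unactivated.

Step 8
Reactants: 15 (3R,4S)-6-bromo-3,4-bis(tert-butyldimethylsilyloxy)-8-iodo-2,2-dimethylchromane
Product: 16 (3R,4S)-8-(benzyloxy)-6-bromo-3,4-bis(tert-butyldimethylsilyloxy)-2,2-dimethylchromane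
Conditions: CuI (10 mol %), 3,4,7,8-tetramethyl-1,10-phenanthroline (20 mol %), Cs2CO3 (1.5 equiv), BnOH (3 equiv), toluene, 80 °C
Reagents that add atoms: benzyl alcohol, OCc1ccccc1
Why: Ullmann-type Cu-catalysed C–O coupling of an aryl iodide with a primary alcohol; at 80 °C the aryl bromide should not react.

Step 9
Reactants: 16 (3R,4S)-8-(benzyloxy)-6-bromo-3,4-bis(tert-butyldimethylsilyloxy)-2,2-dimethylchromane
Product: 19 [(3R,4S)-8-(benzyloxy)-3,4-bis(tert-butyldimethylsilyloxy)-2,2-dimethylchroman-6-yl]boronic acid, via aryllithium 17 (not isolated), via lithium aryltriisopropoxyborate 18 (not isolated)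
Conditions: n-BuLi (1.1 equiv), THF, −78 °C; B(OiPr)3, −78 °C to rt; aq NH4Cl
Reagents that add atoms: triisopropyl borate, CC(C)OB(OC(C)C)OC(C)C; water, O
Why: bromine–lithium exchange, borate trapping and hydrolysis, the standard route to an arylboronic acid; silyl and benzyl ethers tolerate n-BuLi at −78 °C.

Step 10
Reactants: 20 7-hydroxychromone
Product: 21 7-(benzyloxy)chromone
Conditions: BnBr (1.1 equiv), K2CO3, DMF, rt
Reagents that add atoms: benzyl bromide, BrCc1ccccc1
Why: Williamson O-alkylation of the acidic 7-hydroxyl under mild carbonate conditions that leave the chromone ring closed.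

Step 11
Reactants: 19 [(3R,4S)-8-(benzyloxy)-3,4-bis(tert-butyldimethylsilyloxy)-2,2-dimethylchroman-6-yl]boronic acid; 21 7-(benzyloxy)chromone
Product: 22 (2S)-7-(benzyloxy)-2-[(3R,4S)-8-(benzyloxy)-3,4-bis(tert-butyldimethylsilyloxy)-2,2-dimethylchroman-6-yl]chroman-4-one
Conditions: Pd(OCOCF3)2 (5 mol %), (R)-t-BuPyOx (6 mol %), NH4PF6 (30 mol %), H2O (5 equiv), 21 (1.5 equiv), ClCH2CH2Cl, 60 °C
Reagents that add atoms: none
Why: asymmetric conjugate addition of an arylboronic acid to a chromone catalysed by a cationic divalent palladium–pyridine-oxazoline complex; the ligand fixes the face of aryl transfer and so sets the 2S center, and the boronic acid has no ortho substituent.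

Step 12
Reactants: 22 (2S)-7-(benzyloxy)-2-[(3R,4S)-8-(benzyloxy)-3,4-bis(tert-butyldimethylsilyloxy)-2,2-dimethylchroman-6-yl]chroman-4-one
Product: 23 (2S)-7-hydroxy-2-[(3R,4S)-8-hydroxy-3,4-bis(tert-butyldimethylsilyloxy)-2,2-dimethylchroman-6-yl]chroman-4-one
Conditions: H2 (1 atm), Pd/C (10 %), EtOAc, rt, stopped at full debenzylation
Reagents that add atoms: none
Why: hydrogenolysis of the two aryl benzyl ethers under neutral conditions; the C4 silyl ether shields the benzylic C4–O bond and flavanones normally survive this debenzylation.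

Step 13
Reactants: 23 (2S)-7-hydroxy-2-[(3R,4S)-8-hydroxy-3,4-bis(tert-butyldimethylsilyloxy)-2,2-dimethylchroman-6-yl]chroman-4-one
Product: 24 (2S)-7-hydroxy-2-[(3R,4S)-3,4,8-trihydroxy-2,2-dimethylchroman-6-yl]chroman-4-one (target)
Conditions: HF·pyridine, THF/pyridine, 0 °C to rt
Reagents that add atoms: none
Why: fluoride desilylation under buffered, weakly acidic conditions, which avoids both base-induced opening of the flavanone (loss of the 2S center) and acid ionisation at benzylic C4.

**Compound list**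
1 | 2,4,6-tribromophenol | Oc1c(Br)cc(Br)cc1Br | starting material
2 | (2,4,6-tribromophenoxy)trimethylsilane (formed in the flask) | C[Si](C)(C)Oc1c(Br)cc(Br)cc1Br | intermediate
3 | 2,4-dibromo-6-(trimethylsilyl)phenol | Oc1c(Br)cc(Br)cc1[Si](C)(C)C | intermediate
4 | [2,4-dibromo-6-(trimethylsilyl)phenoxy]trimethylsilane (formed in the flask) | C[Si](C)(C)Oc1c(Br)cc(Br)cc1[Si](C)(C)C | intermediate
5 | lithium 4-bromo-2,6-bis(trimethylsilyl)phenoxide (formed in the flask) | [Li+].[O-]c1c([Si](C)(C)C)cc(Br)cc1[Si](C)(C)C | intermediate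
6 | 4-bromo-2,6-bis(trimethylsilyl)phenyl trifluoromethanesulfonate | C[Si](C)(C)c1cc(Br)cc([Si](C)(C)C)c1OS(=O)(=O)C(F)(F)F | intermediate
7 | 3-methylbut-2-enal | CC(C)=CC=O | starting material
8 | 5-bromo-3-(trimethylsilyl)benzyne (formed in the flask) | C[Si](C)(C)C1=CC(Br)=CC#C1 | intermediate
9 | 4-bromo-2-(2-methylprop-1-enyl)-6-(trimethylsilyl)-2H-benzoxete (formed in the flask) | CC(C)=CC1Oc2c1cc(Br)cc2[Si](C)(C)C | intermediate
10 | (Z)-4-bromo-6-(3-methylbut-2-enylidene)-2-(trimethylsilyl)cyclohexa-2,4-dien-1-one, ortho-quinone methide (formed in the flask) | O=C1/C(=C\C=C(C)C)C=C(Br)C=C1[Si](C)(C)C | intermediate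
11 | 6-bromo-2,2-dimethyl-8-(trimethylsilyl)-2H-chromene | CC1(C)Oc2c(cc(Br)cc2C=C1)[Si](C)(C)C | intermediate
12 | (3R,4R)-6-bromo-3,4-epoxy-2,2-dimethyl-8-(trimethylsilyl)chromane | CC1(C)Oc2c([Si](C)(C)C)cc(Br)cc2[C@H]3O[C@@H]13 | intermediate
13 | (3R,4S)-6-bromo-2,2-dimethyl-8-(trimethylsilyl)chromane-3,4-diol (trans) | CC1(C)Oc2c([Si](C)(C)C)cc(Br)cc2[C@H](O)[C@H]1O | intermediate
14 | (3R,4S)-6-bromo-3,4-bis(tert-butyldimethylsilyloxy)-2,2-dimethyl-8-(trimethylsilyl)chromane | CC1(C)Oc2c([Si](C)(C)C)cc(Br)cc2[C@H](O[Si](C)(C)C(C)(C)C)[C@H]1O[Si](C)(C)C(C)(C)C | intermediate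
15 | (3R,4S)-6-bromo-3,4-bis(tert-butyldimethylsilyloxy)-8-iodo-2,2-dimethylchromane | CC1(C)Oc2c(I)cc(Br)cc2[C@H](O[Si](C)(C)C(C)(C)C)[C@H]1O[Si](C)(C)C(C)(C)C | intermediate
16 | (3R,4S)-8-(benzyloxy)-6-bromo-3,4-bis(tert-butyldimethylsilyloxy)-2,2-dimethylchromane | CC1(C)Oc2c(OCc3ccccc3)cc(Br)cc2[C@H](O[Si](C)(C)C(C)(C)C)[C@H]1O[Si](C)(C)C(C)(C)C | intermediate
17 | [(3R,4S)-8-(benzyloxy)-3,4-bis(tert-butyldimethylsilyloxy)-2,2-dimethylchroman-6-yl]lithium (formed in the flask) | CC1(C)Oc2c(OCc3ccccc3)cc([Li])cc2[C@H](O[Si](C)(C)C(C)(C)C)[C@H]1O[Si](C)(C)C(C)(C)C | intermediate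
18 | lithium [(3R,4S)-8-(benzyloxy)-3,4-bis(tert-butyldimethylsilyloxy)-2,2-dimethylchroman-6-yl]triisopropoxyborate (formed in the flask) | [Li+].CC1(C)Oc2c(OCc3ccccc3)cc([B-](OC(C)C)(OC(C)C)OC(C)C)cc2[C@H](O[Si](C)(C)C(C)(C)C)[C@H]1O[Si](C)(C)C(C)(C)C | intermediate
19 | [(3R,4S)-8-(benzyloxy)-3,4-bis(tert-butyldimethylsilyloxy)-2,2-dimethylchroman-6-yl]boronic acid | CC1(C)Oc2c(OCc3ccccc3)cc(B(O)O)cc2[C@H](O[Si](C)(C)C(C)(C)C)[C@H]1O[Si](C)(C)C(C)(C)C | intermediate
20 | 7-hydroxychromone | O=c1ccoc2cc(O)ccc12 | starting material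
21 | 7-(benzyloxy)chromone | O=c1ccoc2cc(OCc3ccccc3)ccc12 | intermediate
22 | (2S)-7-(benzyloxy)-2-[(3R,4S)-8-(benzyloxy)-3,4-bis(tert-butyldimethylsilyloxy)-2,2-dimethylchroman-6-yl]chroman-4-one | CC1(C)Oc2c(OCc3ccccc3)cc([C@@H]3CC(=O)c4ccc(OCc5ccccc5)cc4O3)cc2[C@H](O[Si](C)(C)C(C)(C)C)[C@H]1O[Si](C)(C)C(C)(C)C | intermediate
23 | (2S)-7-hydroxy-2-[(3R,4S)-8-hydroxy-3,4-bis(tert-butyldimethylsilyloxy)-2,2-dimethylchroman-6-yl]chroman-4-one | CC1(C)Oc2c(O)cc([C@@H]3CC(=O)c4ccc(O)cc4O3)cc2[C@H](O[Si](C)(C)C(C)(C)C)[C@H]1O[Si](C)(C)C(C)(C)C | intermediate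
24 | (2S)-7-hydroxy-2-[(3R,4S)-3,4,8-trihydroxy-2,2-dimethylchroman-6-yl]chroman-4-one | CC1(C)Oc2c(O)cc([C@@H]3CC(=O)c4ccc(O)cc4O3)cc2[C@H](O)[C@H]1O | target

**Step count**
Total steps: 13. Longest linear sequence: 12 (steps 1–9 and 11–13; step 10 prepares the chromone partner).

**Steps most likely to fail**

Step 3. Possible failures are addition of the aldehyde oxygen to the wrong aryne carbon, capture of the ortho-quinone methide by a second aryne, and fluoride-induced self-condensation of the enal. The fallback sets out from 3 and returns at 11. Compound 3 is deprotonated with i-PrMgCl (1 equiv) and the bromine ortho to the phenoxide oxygen is exchanged with n-BuLi (THF, −78 °C, chelation by the phenoxide); a DMF quench should give 5-bromo-2-hydroxy-3-(trimethylsilyl)benzaldehyde F1. Addition of 2-methylprop-1-enylmagnesium bromide (2.2 equiv, THF, 0 °C) should give 4-bromo-2-(1-hydroxy-3-methylbut-2-enyl)-6-(trimethylsilyl)phenol F2. Warming F2 in toluene (80–110 °C, neutral alumina) should eliminate water to the same ortho-quinone methide 10, which closes to 11. In this sequence the C4a–C4 bond is fixed by the formyl position, so no aryne regiochemistry is involved.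

Step 11. Possible failures are protodeboronation outrunning transmetalation and poor facial selectivity on the chromone. The fallback sets out from 16 and returns at 22. Bromine–lithium exchange of 16 (n-BuLi, THF, −78 °C) and a DMF quench should give (3R,4S)-8-(benzyloxy)-3,4-bis(tert-butyldimethylsilyloxy)-2,2-dimethylchromane-6-carbaldehyde F3. Claisen–Schmidt condensation with commercial 1-[4-(benzyloxy)-2-hydroxyphenyl]ethanone (KOH, EtOH, rt) should give the (E)-2'-hydroxychalcone F4. Intramolecular oxa-Michael closure (NaOAc, EtOH, reflux, optionally with a quinidine- or quinine-derived thiourea, the pseudoenantiomer chosen to bias the closure to the 2S flavanone) should give 22 together with its 2R epimer F5. The two are diastereomers that should be separable by chromatography, and F5 is returned to the equilibrium under the same conditions.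

Step 8. Possible failures are slow coupling at the hindered iodide, loss of a silyl ether to benzyl alkoxide at 80 °C, and partial reaction at the bromide. The fallback sets out from 15 and returns at 16. Iodine–magnesium exchange with i-PrMgCl·LiCl (THF, −40 °C, where the iodide reacts far faster than the bromide), trapping with B(OMe)3 and oxidation with H2O2/NaOH at 0 °C should give (3R,4S)-6-bromo-3,4-bis(tert-butyldimethylsilyloxy)-2,2-dimethylchroman-8-ol F6. O-Benzylation (BnBr, K2CO3, DMF, rt) should then give 16.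

**Further compounds**
F1 | step 3 | 5-bromo-2-hydroxy-3-(trimethylsilyl)benzaldehyde | O=Cc1cc(Br)cc([Si](C)(C)C)c1O
F2 | step 3 | 4-bromo-2-(1-hydroxy-3-methylbut-2-enyl)-6-(trimethylsilyl)phenol | CC(C)=CC(O)c1cc(Br)cc([Si](C)(C)C)c1O
F3 | step 11 | (3R,4S)-8-(benzyloxy)-3,4-bis(tert-butyldimethylsilyloxy)-2,2-dimethylchromane-6-carbaldehyde | CC1(C)Oc2c(OCc3ccccc3)cc(C=O)cc2[C@H](O[Si](C)(C)C(C)(C)C)[C@H]1O[Si](C)(C)C(C)(C)C
F4 | step 11 | (E)-1-[4-(benzyloxy)-2-hydroxyphenyl]-3-[(3R,4S)-8-(benzyloxy)-3,4-bis(tert-butyldimethylsilyloxy)-2,2-dimethylchroman-6-yl]prop-2-en-1-one | CC1(C)Oc2c(OCc3ccccc3)cc(/C=C/C(=O)c3ccc(OCc4ccccc4)cc3O)cc2[C@H](O[Si](C)(C)C(C)(C)C)[C@H]1O[Si](C)(C)C(C)(C)C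
F5 | step 11 | (2R)-7-(benzyloxy)-2-[(3R,4S)-8-(benzyloxy)-3,4-bis(tert-butyldimethylsilyloxy)-2,2-dimethylchroman-6-yl]chroman-4-one | CC1(C)Oc2c(OCc3ccccc3)cc([C@H]3CC(=O)c4ccc(OCc5ccccc5)cc4O3)cc2[C@H](O[Si](C)(C)C(C)(C)C)[C@H]1O[Si](C)(C)C(C)(C)C
F6 | step 8 | (3R,4S)-6-bromo-3,4-bis(tert-butyldimethylsilyloxy)-2,2-dimethylchroman-8-ol | CC1(C)Oc2c(O)cc(Br)cc2[C@H](O[Si](C)(C)C(C)(C)C)[C@H]1O[Si](C)(C)C(C)(C)C
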